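**Retrosynthetic overview**

1. Ring numbering used throughout: C1 (C=O), C2 (carries CH2OH), C3 (=CH), C4 (O-propanoyl), C5 (isopropyl), C6 (O-butenoyl). Last disconnections: C2–CH2OH (Morita–Baylis–Hillman reaction with formaldehyde) and the C6–O ester.
2. Ring disconnection: C2=C3 (intramolecular Horner–Wadsworth–Emmons) together with C1–C2 (Roskamp homologation) in one flask, a [5+1] annulation of the C3–C4–C5–C6–C1 dialdehyde with a one-carbon diazophosphonate.
3. Enabling feature: the C6 hydroxyl is a γ-hydroxyl of the C3 aldehyde and is 1,3-anti to O4. In the dialdehyde it locks C3 as an oxolane lactol (ring O6–C6–C5–C4–C3, absent from the target), so only the C1 aldehyde accepts C2 and the ketone must end up next to C6; the lactol is cleaved in the ring closure.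
4. The dialdehyde comes from double ozonolysis of a 1,3-anti diol monopropanoate: anti-aldol (sets C4, C5), then Evans–Tishchenko reduction (sets C6 and puts the propanoate on O4 only).
5. Ring order: temporary oxolane (step 6), then the cyclohexenone (step 7), the only carbocycle made.

Key step: step 7

Remark: lactol 14 and ketophosphonate 16 are anomeric mixtures, so their hemiacetal carbon is written without configuration; dimethyl (diazomethyl)phosphonate 15 is taken as the commercial Seyferth–Gilbert reagent.

**Route**

Step 1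
Reactants: 1 (R)-4-benzyl-1,3-oxazolidin-2-one; 2 3-methylbutanoyl chloride
Product: 3 (R)-4-benzyl-3-(3-methylbutanoyl)-1,3-oxazolidin-2-one
Conditions: n-BuLi, THF, −78 °C; then 2, −78 to 0 °C
Reagents that add atoms: none
Why: N-acylation of the lithiated oxazolidinone by the acid chloride (standard auxiliary loading) should be clean; no stereocentre is formed.

Step 2
Reactants: 3 (R)-4-benzyl-3-(3-methylbutanoyl)-1,3-oxazolidin-2-one; 4 (2E)-3-phenylprop-2-enal (cinnamaldehyde)
Product: 6 (R)-4-benzyl-3-[(2S,3S,4E)-3-hydroxy-5-phenyl-2-(propan-2-yl)pent-4-enoyl]-1,3-oxazolidin-2-one, via O-trimethylsilyl aldol ether 5 (not isolated)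
Conditions: MgCl2 (0.2 equiv), Et3N, TMSCl, EtOAc, 23 °C; then 1 M HCl, THF
Reagents that add atoms: chlorotrimethylsilane, C[Si](C)(C)Cl (silyl group of intermediate 5 only; not retained in 6)
Why: Magnesium-halide-catalysed direct anti-aldol reaction of an N-acyloxazolidinone with a non-enolisable enal: the chelated (Z)-magnesium enolate is attacked anti to the benzyl group through a boat transition state, which should set C2 (S, the future C5) and C3 (S, the future C4) in the 2,3-anti relationship, silyl transfer releasing the catalyst.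

Step 3
Reactants: 6 (R)-4-benzyl-3-[(2S,3S,4E)-3-hydroxy-5-phenyl-2-(propan-2-yl)pent-4-enoyl]-1,3-oxazolidin-2-one; 7 N,O-dimethylhydroxylamine hydrochloride
Product: 8 (2S,3S,4E)-3-hydroxy-N-methoxy-N-methyl-5-phenyl-2-(propan-2-yl)pent-4-enamide
Conditions: AlMe3, CH2Cl2, −10 °C to rt
Reagents that add atoms: none
Why: Weinreb transamidation: the aluminium amide, anchored on the free β-hydroxyl, attacks the exocyclic imide carbonyl and expels the auxiliary without touching the two stereocentres.

Step 4
Reactants: 8 (2S,3S,4E)-3-hydroxy-N-methoxy-N-methyl-5-phenyl-2-(propan-2-yl)pent-4-enamide; 9 (2-methylprop-1-en-1-yl)magnesium bromide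
Product: 10 (5S,6S,7E)-6-hydroxy-2-methyl-8-phenyl-5-(propan-2-yl)octa-2,7-dien-4-one
Conditions: 9 (3 equiv), THF, −78 to 0 °C; aq. NH4Cl
Reagents that add atoms: none
Why: Weinreb ketone synthesis: the magnesium chelate of the tetrahedral adduct prevents over-addition, and the β,β-dimethyl enone (chosen over a vinyl ketone) should resist conjugate addition of the released amine and later single-electron reduction.

Step 5
Reactants: 10 (5S,6S,7E)-6-hydroxy-2-methyl-8-phenyl-5-(propan-2-yl)octa-2,7-dien-4-one; 11 propanal
Product: 12 (1E,3S,4R,5S)-5-hydroxy-7-methyl-1-phenyl-4-(propan-2-yl)octa-1,6-dien-3-yl propanoate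
Conditions: SmI2 (0.3 equiv, premixed with 11), THF, −10 °C, dark
Reagents that add atoms: none
Why: Evans–Tishchenko reduction: the samarium-bound hemiacetal formed from the hydroxyl of 10 and propanal delivers hydride to the ketone through a six-membered chair, which should give the 1,3-anti carbinol (new centre, the future C6) and leave the propanoate on the aldol oxygen only (the future O4).

Step 6
Reactants: 12 (1E,3S,4R,5S)-5-hydroxy-7-methyl-1-phenyl-4-(propan-2-yl)octa-1,6-dien-3-yl propanoate
Product: 14 (3R,4R,5R)-5-formyl-2-hydroxy-4-(propan-2-yl)oxolan-3-yl propanoate (both anomers), via open-chain hydroxy dialdehyde 13 (not isolated)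
Conditions: O3, CH2Cl2, −78 °C; then Me2S, −78 °C to rt; benzaldehyde removed by rapid silica filtration
Reagents that add atoms: ozone, [O-][O+]=O
Why: Ozonolysis with reductive work-up cleaves both electron-rich alkenes, and the γ-hydroxy aldehyde so formed should close spontaneously to the five-membered lactol, so that only the aldehyde alpha to the ring oxygen stays free; no stereocentre of the chain is touched.

Step 7
Reactants: 14 (3R,4R,5R)-5-formyl-2-hydroxy-4-(propan-2-yl)oxolan-3-yl propanoate; 15 dimethyl (diazomethyl)phosphonate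
Product: 18 (1S,5R,6R)-5-hydroxy-4-oxo-6-(propan-2-yl)cyclohex-2-en-1-yl propanoate, via ketophosphonate lactol 16 (not isolated), via open-chain ketophosphonate aldehyde 17 (not isolated)
Conditions: SnCl2 (0.2 equiv), CH2Cl2, 0 °C to rt; then solvent switch, LiCl, iPr2NEt, MeCN (0.01 M), rt
Reagents that add atoms: none
Why: SnCl2 activates the only free aldehyde (C1; the C3 aldehyde is locked as the oxolane lactol by O6), the diazo carbon adds, and a 1,2-hydride shift with loss of N2 should give the β-ketophosphonate 16 (Roskamp homologation, C1–C2 bond). With LiCl/iPr2NEt the lactol opens by ring–chain tautomerism to the hydroxy aldehyde 17, whose lithium-chelated phosphonate carbanion adds to C3 and expels dimethyl phosphate through the oxaphosphetane (intramolecular Horner–Wadsworth–Emmons reaction under Masamune–Roush conditions on a lactol, as in carbasugar cyclohexenone syntheses), forming C2=C3. The cyclohexenone closes in the 6-(enolendo)-exo-trig mode, and the oxolane is cleaved in the same event, releasing O6–H for step 10. No stereocentre is created: C4 and C5 are carried through, and C6, the only centre that can enolise in 16 to 18, should settle in the required configuration because the 6-OH then lies equatorial, trans to the C5 isopropyl group and clear of the axial C4 ester. The step needs chemoselectivity between two aldehydes and the right regiochemistry (ketone next to C6, alkene CH next to C4); both are secured by the lactol, since only the aldehyde alpha to the ring oxygen is free to be homologated. High dilution suppresses intermolecular olefination, and once the ring has formed the trans-1,3 relationship of O4 and O6 rules out acyl migration.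

Step 8
Reactants: 19 2-[(tert-butyldimethylsilyl)oxy]acetaldehyde; 20 ethyl 2-(triphenyl-λ5-phosphanylidene)propanoate
Product: 21 ethyl (2E)-4-[(tert-butyldimethylsilyl)oxy]-2-methylbut-2-enoate
Conditions: CH2Cl2, rt
Reagents that add atoms: none
Why: Wittig olefination with a stabilised, α-branched ylide should give the (E)-trisubstituted enoate.

Step 9
Reactants: 21 ethyl (2E)-4-[(tert-butyldimethylsilyl)oxy]-2-methylbut-2-enoate
Product: 22 (2E)-4-[(tert-butyldimethylsilyl)oxy]-2-methylbut-2-enoic acid
Conditions: LiOH, THF/H2O, 0 °C to rt; then 1 M HCl to pH 4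
Reagents that add atoms: lithium hydroxide, [Li+].[OH-]
Why: Saponification of the ethyl ester; the primary silyl ether and the alkene geometry should survive aqueous LiOH at or below rt.

Step 10
Reactants: 18 (1S,5R,6R)-5-hydroxy-4-oxo-6-(propan-2-yl)cyclohex-2-en-1-yl propanoate; 22 (2E)-4-[(tert-butyldimethylsilyl)oxy]-2-methylbut-2-enoic acid
Product: 23 (1R,5S,6S)-2-oxo-6-(propan-2-yl)-5-(propanoyloxy)cyclohex-3-en-1-yl (2E)-4-[(tert-butyldimethylsilyl)oxy]-2-methylbut-2-enoate
Conditions: N,N'-diisopropylcarbodiimide (DIC), DMAP (0.1 equiv), CH2Cl2, 0 °C to rt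
Reagents that add atoms: none
Why: Steglich esterification of the only free hydroxyl (the C6 ketol OH) should proceed with retention at C6, since only the O–H bond is involved.

Step 11
Reactants: 23 (1R,5S,6S)-2-oxo-6-(propan-2-yl)-5-(propanoyloxy)cyclohex-3-en-1-yl (2E)-4-[(tert-butyldimethylsilyl)oxy]-2-methylbut-2-enoate; 24 formaldehyde (37% aqueous solution)
Product: 25 (1R,5S,6S)-3-(hydroxymethyl)-2-oxo-6-(propan-2-yl)-5-(propanoyloxy)cyclohex-3-en-1-yl (2E)-4-[(tert-butyldimethylsilyl)oxy]-2-methylbut-2-enoate
Conditions: DMAP (0.3 equiv), THF/H2O, rt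
Reagents that add atoms: none
Why: Morita–Baylis–Hillman hydroxymethylation: DMAP adds to C3, the ammonium enolate is hydroxymethylated at C2 and loss of DMAP restores C2=C3; the trisubstituted side-chain enoate should stay inert and no stereocentre is formed.

Step 12
Reactants: 25 (1R,5S,6S)-3-(hydroxymethyl)-2-oxo-6-(propan-2-yl)-5-(propanoyloxy)cyclohex-3-en-1-yl (2E)-4-[(tert-butyldimethylsilyl)oxy]-2-methylbut-2-enoate
Product: 26 (1R,5S,6S)-3-(hydroxymethyl)-2-oxo-6-(propan-2-yl)-5-(propanoyloxy)cyclohex-3-en-1-yl (2E)-4-hydroxy-2-methylbut-2-enoate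
Conditions: HF·pyridine, pyridine, THF, 0 °C to rt
Reagents that add atoms: none
Why: Buffered fluoride desilylation should cleave the primary allylic silyl ether while the three esters and the enone, all base-sensitive, stay intact.

**Compound list**

1 | (R)-4-benzyl-1,3-oxazolidin-2-one | O=C1N[C@H](Cc2ccccc2)CO1 | starting material
2 | 3-methylbutanoyl chloride | CC(C)CC(Cl)=O | starting material
3 | (R)-4-benzyl-3-(3-methylbutanoyl)-1,3-oxazolidin-2-one | CC(C)CC(=O)N1[C@H](Cc2ccccc2)COC1=O | intermediate
4 | (2E)-3-phenylprop-2-enal | O=C/C=C/c1ccccc1 | starting material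
5 | (R)-4-benzyl-3-{(2S,3S,4E)-5-phenyl-2-(propan-2-yl)-3-[(trimethylsilyl)oxy]pent-4-enoyl}-1,3-oxazolidin-2-one | c1ccccc1/C=C/[C@H](O[Si](C)(C)C)[C@H](C(C)C)C(=O)N1[C@H](Cc2ccccc2)COC1=O | intermediate (not isolated)
6 | (R)-4-benzyl-3-[(2S,3S,4E)-3-hydroxy-5-phenyl-2-(propan-2-yl)pent-4-enoyl]-1,3-oxazolidin-2-one | c1ccccc1/C=C/[C@H](O)[C@H](C(C)C)C(=O)N1[C@H](Cc2ccccc2)COC1=O | intermediate
7 | N,O-dimethylhydroxylamine hydrochloride | CNOC.Cl | starting material
8 | (2S,3S,4E)-3-hydroxy-N-methoxy-N-methyl-5-phenyl-2-(propan-2-yl)pent-4-enamide | c1ccccc1/C=C/[C@H](O)[C@H](C(C)C)C(=O)N(C)OC | intermediate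
9 | (2-methylprop-1-en-1-yl)magnesium bromide | CC(C)=C[Mg]Br | starting material
10 | (5S,6S,7E)-6-hydroxy-2-methyl-8-phenyl-5-(propan-2-yl)octa-2,7-dien-4-one | c1ccccc1/C=C/[C@H](O)[C@H](C(C)C)C(=O)C=C(C)C | intermediate
11 | propanal | CCC=O | starting material
12 | (1E,3S,4R,5S)-5-hydroxy-7-methyl-1-phenyl-4-(propan-2-yl)octa-1,6-dien-3-yl propanoate | c1ccccc1/C=C/[C@H](OC(=O)CC)[C@H](C(C)C)[C@@H](O)C=C(C)C | intermediate
13 | (2R,3R,4R)-4-hydroxy-1,5-dioxo-3-(propan-2-yl)pentan-2-yl propanoate | O=C[C@H](OC(=O)CC)[C@H](C(C)C)[C@@H](O)C=O | intermediate (not isolated)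
14 | (3R,4R,5R)-5-formyl-2-hydroxy-4-(propan-2-yl)oxolan-3-yl propanoate (both C2 epimers) | O=C[C@@H]1OC(O)[C@H](OC(=O)CC)[C@@H]1C(C)C | intermediate
15 | dimethyl (diazomethyl)phosphonate | COP(=O)(OC)C=[N+]=[N-] | starting material
16 | (3R,4S,5R)-5-[2-(dimethoxyphosphoryl)acetyl]-2-hydroxy-4-(propan-2-yl)oxolan-3-yl propanoate (both C2 epimers) | COP(=O)(OC)CC(=O)[C@@H]1OC(O)[C@H](OC(=O)CC)[C@@H]1C(C)C | intermediate (not isolated)
17 | (2R,3R,4R)-6-(dimethoxyphosphoryl)-4-hydroxy-1,5-dioxo-3-(propan-2-yl)hexan-2-yl propanoate | O=C[C@H](OC(=O)CC)[C@H](C(C)C)[C@@H](O)C(=O)CP(=O)(OC)OC | intermediate (not isolated)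
18 | (1S,5R,6R)-5-hydroxy-4-oxo-6-(propan-2-yl)cyclohex-2-en-1-yl propanoate | CCC(=O)O[C@H]1C=CC(=O)[C@H](O)[C@H]1C(C)C | intermediate
19 | 2-[(tert-butyldimethylsilyl)oxy]acetaldehyde | CC(C)(C)[Si](C)(C)OCC=O | starting material
20 | ethyl 2-(triphenyl-λ5-phosphanylidene)propanoate | CCOC(=O)C(C)=P(c1ccccc1)(c1ccccc1)c1ccccc1 | starting material
21 | ethyl (2E)-4-[(tert-butyldimethylsilyl)oxy]-2-methylbut-2-enoate | CCOC(=O)/C(C)=C/CO[Si](C)(C)C(C)(C)C | intermediate
22 | (2E)-4-[(tert-butyldimethylsilyl)oxy]-2-methylbut-2-enoic acid | OC(=O)/C(C)=C/CO[Si](C)(C)C(C)(C)C | intermediate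
23 | (1R,5S,6S)-2-oxo-6-(propan-2-yl)-5-(propanoyloxy)cyclohex-3-en-1-yl (2E)-4-[(tert-butyldimethylsilyl)oxy]-2-methylbut-2-enoate | CCC(=O)O[C@H]1C=CC(=O)[C@H](OC(=O)/C(C)=C/CO[Si](C)(C)C(C)(C)C)[C@H]1C(C)C | intermediate
24 | formaldehyde | C=O | starting material
25 | (1R,5S,6S)-3-(hydroxymethyl)-2-oxo-6-(propan-2-yl)-5-(propanoyloxy)cyclohex-3-en-1-yl (2E)-4-[(tert-butyldimethylsilyl)oxy]-2-methylbut-2-enoate | CCC(=O)O[C@H]1C=C(CO)C(=O)[C@H](OC(=O)/C(C)=C/CO[Si](C)(C)C(C)(C)C)[C@H]1C(C)C | intermediate
26 | (1R,5S,6S)-3-(hydroxymethyl)-2-oxo-6-(propan-2-yl)-5-(propanoyloxy)cyclohex-3-en-1-yl (2E)-4-hydroxy-2-methylbut-2-enoate | CCC(=O)O[C@H]1C=C(CO)C(=O)[C@H](OC(=O)/C(C)=C/CO)[C@H]1C(C)C | target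

**Step count and risks**

Total step count: 12. Longest linear sequence: 10 steps (steps 1 to 7, then 10 to 12); steps 8 and 9 make the side-chain acid.

Steps most likely to fail:

1. Step 7 (key step). What may go wrong: incomplete lactol control, so that the diazo reagent also homologates the masked C3 aldehyde; base-induced propanoyl migration from O4 to the freed O6 or to the anomeric oxygen before the ring closes; enolisation of the α-acyloxy aldehyde with loss of configuration at C4. The fallback sets out from 14. The free aldehyde would be homologated with ethereal diazomethane (0 °C) to the methyl ketone (3R,4S,5R)-5-acetyl-2-hydroxy-4-(propan-2-yl)oxolan-3-yl propanoate F1. The same C2=C3 bond would then be closed by an amine-salt-catalysed intramolecular aldol condensation (dibenzylammonium trifluoroacetate, toluene, 50 °C), which runs without alkoxide or carbanion bases. This comes back to the route at 18.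

2. Step 11. What may go wrong: sluggish conjugate addition of DMAP at C3 beside the axial C4 ester, so that ester cleavage or acyl transfer by DMAP and water, and epimerisation at C6, take over during long reaction times. The fallback sets out from 23. α-Iodination (I2, pyridine, CH2Cl2, rt) should give the iodoenone (1R,5R,6S)-3-iodo-2-oxo-6-(propan-2-yl)-5-(propanoyloxy)cyclohex-3-en-1-yl (2E)-4-[(tert-butyldimethylsilyl)oxy]-2-methylbut-2-enoate F2. Stille coupling with (tributylstannyl)methanol (Pd(PPh3)4, dioxane, 80 °C) would install the hydroxymethyl group under neutral conditions. This comes back to the route at 25.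

3. Step 2. What may go wrong: slow soft enolisation and silyl transfer with the β-branched acyl group, giving low conversion and retro-aldol erosion of the anti selectivity. The fallback sets out from 3. The preformed dibutylboron enolate (Bu2BOTf, iPr2NEt, CH2Cl2, −78 °C) would be added to cinnamaldehyde 4 precomplexed with Et2AlCl. This is an irreversible, Lewis-acid-mediated addition through an open transition state on the same face of the chelated enolate, in place of the catalytic, reversible magnesium aldol, and should give the same anti adduct. It comes back to the route at 6 and makes no compound outside the list (F0).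

Further compounds
F1 | step 7 | (3R,4S,5R)-5-acetyl-2-hydroxy-4-(propan-2-yl)oxolan-3-yl propanoate (both C2 epimers) | CC(=O)[C@@H]1OC(O)[C@H](OC(=O)CC)[C@@H]1C(C)C
F2 | step 11 | (1R,5R,6S)-3-iodo-2-oxo-6-(propan-2-yl)-5-(propanoyloxy)cyclohex-3-en-1-yl (2E)-4-[(tert-butyldimethylsilyl)oxy]-2-methylbut-2-enoate | CCC(=O)O[C@H]1C=C(I)C(=O)[C@H](OC(=O)/C(C)=C/CO[Si](C)(C)C(C)(C)C)[C@H]1C(C)C
F0 | step 2 | none | none
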